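**Compound numbers used throughout:** 1 1-bromoicosane; 2 triphenylphosphine; 3 icosyl(triphenyl)phosphonium bromide; 4 1-(triisopropylsilyl)-1H-pyrrole-3-carbaldehyde; 5 icosylidenetriphenylphosphorane (ylide, not isolated); 6 3-[(Z)-henicos-1-en-1-yl]-1-(triisopropylsilyl)-1H-pyrrole; 7 3-henicosyl-1-(triisopropylsilyl)-1H-pyrrole; 8 3-henicosyl-1H-pyrrole; 9 the iminium chloride formed from 8 (not isolated); 10 the target, 3-henicosyl-1H-pyrrole-2-carbaldehyde.

## Analysis of the target

Target 10 is a single aromatic pyrrole ring (N1, C2–C5) with a formyl group on C2 and an unbranched, saturated twenty-one-carbon chain (C1'–C21') on the neighbouring C3; N1, C4 and C5 carry hydrogen. There is no stereocentre and no stereogenic double bond, so the problem is one of constitution only: the 2,3-relationship on the ring and the exact length of the chain. The ring is electron-rich. Once the formyl group is present it is tamed as a vinylogous formamide, but the N–H alkylpyrroles on the way are prone to acid-induced oligomerisation and air oxidation, and the N–H is acidic enough to quench carbanions. The main difficulty is that a pyrrole reacts with electrophiles at its α-carbons, so a carbon substituent on the β-carbon C3 cannot be placed by direct substitution of the parent ring, and the 2,3-pattern must be kept apart from the 2,4-pattern. The second difficulty is physical: the C21 chain governs solubility and chromatographic behaviour, and homologues differing by one CH2 cannot be separated, so the chain must be assembled from pieces of defined length by a reaction that cannot scramble it. The plan rests on the C1'–C2' bond of the side chain: C1' can be the formyl carbon of a pyrrole already functionalised at C3 (compound 4), and C2'–C21' is a twenty-carbon unit available as the primary bromide 1. The C2 formyl group is left for the end, where the alkyl group on C3 activates the adjacent α-carbon.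

## Retrosynthetic reasoning

**C2–CHO bond (10 ⇒ 8, through 9).** The formyl group is removed first. An aldehyde on C2 would compete in any olefination at C1', and an α-formyl group is the one substituent that electrophilic substitution of an N–H pyrrole delivers directly. The target is thereby reduced to the monosubstituted pyrrole 8. In the forward direction a Vilsmeier formylation has to choose C2 over C5. C2 is favoured electronically, because the cationic σ-complex places charge on the chain-bearing C3; C5 is favoured sterically, and the product of attack there has to be separated. The iminium salt 9 is hydrolysed in the same flask.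

**N1–H bond (8 ⇒ 7).** The hydrogen on N1 is replaced by a triisopropylsilyl group. This group is needed in the two earlier steps, and it must be off before formylation, because on N1 it screens both α-carbons and would send the electrophile to C4. The forward reaction is a fluoride-induced N–Si cleavage that touches nothing else.

**C1'–C2' single bond (7 ⇒ 6).** The saturated chain has no handle, so a double bond is introduced retrosynthetically at C1'=C2'. This is the retron of a carbonyl olefination, and its geometry is of no consequence. The forward hydrogenation has to reduce the alkene without touching the aromatic ring or the N–Si bond.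

**C1'=C2' double bond (6 ⇒ 4 + 5).** This is the strategic cut. It is the only position in the chain where both fragments are simple: the ring fragment 4 carries its functional group directly on C3, so the β-position is already fixed, and the chain fragment has an even, twenty-carbon count. A cut at C3–C1' would need a β-metallated pyrrole and a C21 electrophile, and cuts further out would need ring fragments with homologated side chains that have to be made. The gain is convergence and an exact 1 + 20 carbon count. The forward olefination must win over proton transfer, which is why the nitrogen of 4 is silylated.

**C–P bond (5 ⇒ 3 ⇒ 1 + 2).** Ylide 5 comes from salt 3 by deprotonation with a non-nucleophilic amide base, and 3 comes from SN2 quaternisation of phosphine 2 by bromide 1.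

## Alternatives that were turned down

**Alternative 1: ring synthesis from an amino acetal and an α-keto ester.**
- Disconnection: the ring is cut at N1–C2 and C3–C4, leading to ethyl 2-oxotetracosanoate (A1) and 2,2-dimethoxyethan-1-amine (A2).
- Forward key step: the amine of A2 condenses with the ketone of A1 (N1–C2). Trifluoroacetic acid then ionises the acetal, the enamine carbon closes on the oxocarbenium ion (C3–C4), and loss of the second methoxy group aromatises the ring to ethyl 3-henicosyl-1H-pyrrole-2-carboxylate (A3).
- For it: the 2,3-pattern is fixed by the way the ring is assembled, no regioisomer can arise, and A3 is a robust, ester-stabilised pyrrole.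
- Against it here: A1 is not a stock chemical and would have to be made from a C22 halide and an oxalate. The condensation has to beat aminolysis of the activated ester. The ester of A3 is at the wrong oxidation level, so reduction with LiAlH4 to (3-henicosyl-1H-pyrrol-2-yl)methanol (A4) and re-oxidation with MnO2 follow, and A4 is a pyrrolylcarbinol that ionises and oligomerises readily.
- Comparison: this route is stronger on regiochemical certainty. The chosen route offers purchasable ring and chain fragments, five steps against six or more, and routine bond-forming steps, with its one weakness confined to a separation at the last step.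

**Alternative 2: bromoformylation of a 4-alkyl lactam.**
- Disconnection: the C2–CHO bond is cut and the ring is traced back to the non-aromatic lactam 4-henicosyl-1,5-dihydro-2H-pyrrol-2-one (A5); the C5–H of the target derives from a C–Br bond.
- Forward key step: the bromoiminium reagent from POBr3 and DMF formylates the methylene carbon next to nitrogen and converts the lactam carbonyl into a C–Br bond, and the ring aromatises to 5-bromo-3-henicosyl-1H-pyrrole-2-carbaldehyde (A6). Hydrogenolysis of the bromide would finish the synthesis.
- For it: the formyl group can only enter at the carbon adjacent to the chain-bearing carbon, the bromine blocks the other α-carbon, and A6 is a stable, acceptor-substituted pyrrole.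
- Against it here: A5 is not available, so the task of attaching a C21 chain to a five-membered heterocycle is only handed to the lactam series, where it costs several steps. N-unsubstituted lactams of this type tautomerise and autoxidise, the reagent is harsh, and an extra dehalogenation in the presence of the aldehyde is needed.
- Comparison: again stronger in regiocontrol, but weaker in step economy and in the accessibility of its precursor. The chosen route solves the chain attachment, the larger part of the problem, by one reliable C=C bond formation between two purchasable pieces.

**Alternative 3: cross-metathesis at C2'=C3'.**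
- Disconnection: the chain is cut one bond further out, giving tert-butyl 2-formyl-3-(prop-2-en-1-yl)-1H-pyrrole-1-carboxylate (A7) and icos-1-ene (A8).
- Forward key step: the second-generation Grubbs catalyst couples A7 with an excess of A8 to tert-butyl 2-formyl-3-[(E)-henicos-2-en-1-yl]-1H-pyrrole-1-carboxylate (A9). Hydrogenation and removal of the carbamate would follow.
- For it: the formyl group is in place before the chain arrives, so no regiochemical question remains at the end; the union is catalytic and the chain partner is a cheap terminal alkene.
- Against it here: A7 must itself be made, and placing an allyl group on C3 next to a formyl group on C2 is the same 2,3-problem moved to the start. Both partners are unhindered terminal alkenes, so the coupling is statistical and self-metathesis products as greasy as A9 must be removed. Ruthenium hydride species can also move the allylic double bond into conjugation with the ring before metathesis, which would shorten the chain by one carbon and give a homologue that cannot be separated after hydrogenation.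
- Comparison: this route is stronger in that it ends without a regioisomer. The chosen route offers a stoichiometric, position-specific olefination in which the 1 + 20 carbon count cannot drift, and precursors that are bought rather than made.

Key step: step 2

Remark on the chemistry: compounds 1, 2 and 4 are taken as purchasable; 10 has no stereocentre, so the Z geometry of 6 only has to form and need not be preserved.

## Route

Step 1
Reactants: 1 1-bromoicosane; 2 triphenylphosphine
Product: 3 icosyl(triphenyl)phosphonium bromide
Conditions: MeCN, reflux, 72 h; trituration with Et2O; drying under vacuum
Reagents that add atoms: none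
Why: SN2 quaternisation of triphenylphosphine by an unhindered primary alkyl bromide (phosphonium salt formation) has no competing elimination; the salt is freed from excess 2 and residual 1 by trituration with ether and is dried thoroughly, because water would quench the ylide in step 2.

Step 2
Reactants: 3 icosyl(triphenyl)phosphonium bromide; 4 1-(triisopropylsilyl)-1H-pyrrole-3-carbaldehyde
Product: 6 3-[(Z)-henicos-1-en-1-yl]-1-(triisopropylsilyl)-1H-pyrrole, via icosylidenetriphenylphosphorane 5 (not isolated)
Conditions: NaN(SiMe3)2 (1.0 M in THF, slightly less than 3), THF, 0 °C, 30 min; then 4, −78 °C → rt
Reagents that add atoms: none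
Why: NaN(SiMe3)2 deprotonates 3 at the carbon next to phosphorus and gives the lithium-free, non-stabilised ylide 5. The ylide carbon adds to the formyl carbon of 4 in an asynchronous [2+2] manner to give an oxaphosphetane, which undergoes syn-cycloreversion, driven by the P=O bond, to the C1'=C2' alkene 6 and triphenylphosphine oxide; this single C–C bond joins the whole chain to C3. The closest known reaction type is the Wittig olefination of aromatic and heteroaromatic aldehydes with alkylidenetriphenylphosphoranes. No ring is closed and no stereocentre is formed; the only stereochemical element is the alkene geometry, which the kinetically preferred cis-oxaphosphetane under salt-free conditions should set as Z and which step 3 erases in any case. The selectivity the step needs is chemoselectivity, carbonyl addition in preference to proton transfer or attack at silicon: the N–Si(iPr)3 group replaces the acidic N–H, which would otherwise protonate 5 and leave an unreactive formylpyrrolide, and its three isopropyl groups shield silicon from the amide base and from the ylide. The nitrogen lone pair stays in the aromatic sextet whatever the N-substituent, so the formyl group of 4 is a vinylogous formamide and less electrophilic than that of benzaldehyde; a non-stabilised ylide is nucleophilic enough for it, and a small excess of 5 with warming to room temperature should bring the reaction to completion. The aldehyde has no α-hydrogen, so enolisation cannot compete.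

Step 3
Reactants: 6 3-[(Z)-henicos-1-en-1-yl]-1-(triisopropylsilyl)-1H-pyrrole
Product: 7 3-henicosyl-1-(triisopropylsilyl)-1H-pyrrole
Conditions: H2 (1 atm), 10% Pd/C, EtOAc, rt
Reagents that add atoms: none
Why: Heterogeneous catalytic hydrogenation of a 1,2-disubstituted alkene; at 1 atm and room temperature the aromatic pyrrole ring and the N–Si bond should not be reduced, both alkene isomers converge on the same saturated chain, and 6 is first passed through silica to remove phosphorus residues that would poison the catalyst.

Step 4
Reactants: 7 3-henicosyl-1-(triisopropylsilyl)-1H-pyrrole
Product: 8 3-henicosyl-1H-pyrrole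
Conditions: Bu4NF, THF, 0 °C → rt; H2O work-up; product kept cold under argon and used at once
Reagents that add atoms: none
Why: Fluoride-induced N–Si cleavage (desilylation) is driven by the strong Si–F bond, the released pyrrolide is protonated on aqueous work-up, and nothing else in 7 reacts with fluoride. The electron-rich N–H pyrrole is formylated without delay to limit oxidation and oligomerisation.

Step 5
Reactants: 8 3-henicosyl-1H-pyrrole
Product: 10 3-henicosyl-1H-pyrrole-2-carbaldehyde (target), via iminium chloride 9 (not isolated)
Conditions: POCl3, DMF, ClCH2CH2Cl, 0 °C → rt; then aq. NaOH, 50 °C; chromatography on SiO2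
Reagents that add atoms: N,N-dimethylformamide, CN(C)C=O (formyl carbon of 10 and the NMe2 group of 9); water, O (aldehyde oxygen); phosphoryl chloride, O=P(Cl)(Cl)Cl (chloride counter-ion of 9 only)
Why: Vilsmeier–Haack formylation: the chloroiminium ion from POCl3 and DMF attacks an α-carbon of the N–H pyrrole, and C2 should be preferred because the σ-complex places positive charge on the alkyl-bearing C3, whereas attack at C5 gains no such stabilisation. Base hydrolysis of iminium salt 9 releases the aldehyde, and the minor product of attack at C5 is to be removed by chromatography.

## Compound list

1 | 1-bromoicosane | CCCCCCCCCCCCCCCCCCCCBr | starting material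
2 | triphenylphosphine | c1ccc(P(c2ccccc2)c2ccccc2)cc1 | starting material
3 | icosyl(triphenyl)phosphonium bromide | CCCCCCCCCCCCCCCCCCCC[P+](c1ccccc1)(c1ccccc1)c1ccccc1.[Br-] | intermediate
4 | 1-(triisopropylsilyl)-1H-pyrrole-3-carbaldehyde | O=Cc1ccn([Si](C(C)C)(C(C)C)C(C)C)c1 | starting material
5 | icosylidenetriphenylphosphorane (ylide) | CCCCCCCCCCCCCCCCCCCC=P(c1ccccc1)(c1ccccc1)c1ccccc1 | intermediate, not isolated
6 | 3-[(Z)-henicos-1-en-1-yl]-1-(triisopropylsilyl)-1H-pyrrole | CCCCCCCCCCCCCCCCCCC/C=C\c1ccn([Si](C(C)C)(C(C)C)C(C)C)c1 | intermediate
7 | 3-henicosyl-1-(triisopropylsilyl)-1H-pyrrole | CCCCCCCCCCCCCCCCCCCCCc1ccn([Si](C(C)C)(C(C)C)C(C)C)c1 | intermediate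
8 | 3-henicosyl-1H-pyrrole | CCCCCCCCCCCCCCCCCCCCCc1cc[nH]c1 | intermediate
9 | N-[(3-henicosyl-1H-pyrrol-2-yl)methylidene]-N-methylmethanaminium chloride | CCCCCCCCCCCCCCCCCCCCCc1cc[nH]c1C=[N+](C)C.[Cl-] | intermediate, not isolated
10 | 3-henicosyl-1H-pyrrole-2-carbaldehyde | CCCCCCCCCCCCCCCCCCCCCc1cc[nH]c1C=O | target

## Step count and least certain steps

Total: 5 steps. Longest linear sequence: 5 steps (1 → 3 → 6 → 7 → 8 → 10); aldehyde 4 enters in step 2.

**Step 2 (key step).** The olefination may be slow or incomplete, because the carbonyl group of 4 is deactivated by conjugation with the ring nitrogen and the C20 ylide 5 is poorly soluble at low temperature. Adventitious moisture would also quench 5 or cleave the N–Si bond, and the resulting pyrrolide would not react. Fallback: carbonyl addition followed by elimination in place of olefination, setting out from 1 and 4 and returning to the route at 7. Bromide 1 is converted with Mg turnings in THF into icosylmagnesium bromide F1, which adds to 4 at 0 °C to give, after NH4Cl work-up, racemic 1-[1-(triisopropylsilyl)-1H-pyrrol-3-yl]henicosan-1-ol F2. Acid-catalysed dehydration (pyridinium p-toluenesulfonate, toluene, 80 °C, molecular sieves) through the pyrrole-stabilised cation gives 3-[(E)-henicos-1-en-1-yl]-1-(triisopropylsilyl)-1H-pyrrole F3, and hydrogenation under the conditions of step 3 gives 7.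

**Step 5.** Discrimination between the two free α-carbons may be insufficient, since attack at C5 competes on steric grounds. Chromatographic resolution of two aldehydes whose polarity is dominated by the same chain may be incomplete, and 8 may oligomerise under acid before it is formylated. Fallback: directed metalation with a removable block at C5 in place of electrophilic substitution, setting out from 8 and returning at 10. Compound 8 is N-acylated with Boc2O and catalytic 4-(dimethylamino)pyridine in MeCN to tert-butyl 3-henicosyl-1H-pyrrole-1-carboxylate F4. Lithium 2,2,6,6-tetramethylpiperidide in THF at −78 °C removes the α-proton remote from the chain (C5, steric control), and hexachloroethane caps this carbon as the chloride, tert-butyl 2-chloro-4-henicosyl-1H-pyrrole-1-carboxylate F5. A second lithiation under the same conditions is directed by the carbamate to the remaining α-carbon, next to the chain, and a DMF quench gives tert-butyl 5-chloro-2-formyl-3-henicosyl-1H-pyrrole-1-carboxylate F6. K2CO3 in MeOH removes the carbamate to give 5-chloro-3-henicosyl-1H-pyrrole-2-carbaldehyde F7, and hydrogenolysis of the C–Cl bond (H2, 10% Pd/C, Et3N, EtOAc) gives 10.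

**Step 3.** Hydrogen uptake may stall through poisoning of the catalyst by phosphorus residues carried over from step 2 or through poor solubility of the waxy substrate, and forcing the conditions risks over-reduction of the heteroaromatic ring. Fallback: stoichiometric, metal-free diimide reduction in place of heterogeneous catalysis, setting out from 6 and returning at 7. Diimide generated in situ from 2-nitrobenzenesulfonohydrazide and Et3N in CH2Cl2 at rt transfers H2 to the C1'=C2' bond in a concerted syn fashion and cannot touch the aromatic ring or the N–Si bond; this fallback makes no new compound (F0).

## Further compounds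

F1 | step 2 | icosylmagnesium bromide | CCCCCCCCCCCCCCCCCCCC[Mg]Br
F2 | step 2 | racemic 1-[1-(triisopropylsilyl)-1H-pyrrol-3-yl]henicosan-1-ol | CCCCCCCCCCCCCCCCCCCCC(O)c1ccn([Si](C(C)C)(C(C)C)C(C)C)c1
F3 | step 2 | 3-[(E)-henicos-1-en-1-yl]-1-(triisopropylsilyl)-1H-pyrrole | CCCCCCCCCCCCCCCCCCC/C=C/c1ccn([Si](C(C)C)(C(C)C)C(C)C)c1
F4 | step 5 | tert-butyl 3-henicosyl-1H-pyrrole-1-carboxylate | CCCCCCCCCCCCCCCCCCCCCc1ccn(C(=O)OC(C)(C)C)c1
F5 | step 5 | tert-butyl 2-chloro-4-henicosyl-1H-pyrrole-1-carboxylate | CCCCCCCCCCCCCCCCCCCCCc1cc(Cl)n(C(=O)OC(C)(C)C)c1
F6 | step 5 | tert-butyl 5-chloro-2-formyl-3-henicosyl-1H-pyrrole-1-carboxylate | CCCCCCCCCCCCCCCCCCCCCc1cc(Cl)n(C(=O)OC(C)(C)C)c1C=O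
F7 | step 5 | 5-chloro-3-henicosyl-1H-pyrrole-2-carbaldehyde | CCCCCCCCCCCCCCCCCCCCCc1cc(Cl)[nH]c1C=O
F0 | step 3 | none | none
A1 | alternative 1 | ethyl 2-oxotetracosanoate | CCCCCCCCCCCCCCCCCCCCCCC(=O)C(=O)OCC
A2 | alternative 1 | 2,2-dimethoxyethan-1-amine (aminoacetaldehyde dimethyl acetal) | COC(CN)OC
A3 | alternative 1 | ethyl 3-henicosyl-1H-pyrrole-2-carboxylate | CCCCCCCCCCCCCCCCCCCCCc1cc[nH]c1C(=O)OCC
A4 | alternative 1 | (3-henicosyl-1H-pyrrol-2-yl)methanol | CCCCCCCCCCCCCCCCCCCCCc1cc[nH]c1CO
A5 | alternative 2 | 4-henicosyl-1,5-dihydro-2H-pyrrol-2-one | CCCCCCCCCCCCCCCCCCCCCC1=CC(=O)NC1
A6 | alternative 2 | 5-bromo-3-henicosyl-1H-pyrrole-2-carbaldehyde | CCCCCCCCCCCCCCCCCCCCCc1cc(Br)[nH]c1C=O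
A7 | alternative 3 | tert-butyl 2-formyl-3-(prop-2-en-1-yl)-1H-pyrrole-1-carboxylate | C=CCc1ccn(C(=O)OC(C)(C)C)c1C=O
A8 | alternative 3 | icos-1-ene | C=CCCCCCCCCCCCCCCCCCC
A9 | alternative 3 | tert-butyl 2-formyl-3-[(E)-henicos-2-en-1-yl]-1H-pyrrole-1-carboxylate | CCCCCCCCCCCCCCCCCC/C=C/Cc1ccn(C(=O)OC(C)(C)C)c1C=O
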